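**Retrosynthetic overview**
- Ring B is opened at C8–C9: a 6-exo vinyl-radical cyclisation of a C8 bromoalkene onto a C9=C11 alkene (sets C9). The alkene comes from a Wittig reaction of a C10 aldehyde with an ylide made from (R)-monomethyl 3-methylglutarate (source of C13).
- Ring A is opened at C1–C10 and C4–C5: an enantioselective [4+2] cycloaddition of the 2-silyloxydiene C1=C2–C3(OSi)=C4Me2 to the (E)-2-methyl-2-enal O=C9H–C10(Me)=C5H–C6.
- Enabling feature: in ring A the only oxygen (on C3) sits next to the gem-dimethyl carbon C4 and 1,4 to C10, which carries the ring B carbon C9. C3–O/C4 is therefore a silyl enol ether retron (nucleophilic C4), C9 can serve as a formyl group activating C5=C10 (electrophilic C5), and the trans ring fusion is encoded in the E geometry of the enal.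
- The enal comes from propargyl alcohol, allyl bromide and methacrolein (bromoallylation, cross-metathesis).
- Ring order: ring A (step 5), then ring B (step 10); C3 is reduced last.

Key step: step 5

Remark: positions are given in labdane numbering (ring A = C1–C5, C10; ring B = C5–C10; side chain C11–C16; C17 on C8; C18/C19 on C4; C20 on C10), and the sense of induction in step 5 is taken from the accepted binding model of 2-substituted enals on the protonated oxazaborolidine.

**Step 1**
Reactants: 1 4-methylpent-1-en-3-one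
Product: 2 tert-butyl(dimethyl)[(4-methylpenta-1,3-dien-3-yl)oxy]silane
Conditions: TBSOTf, Et3N, Et2O, 0 °C
Reagents that add atoms: tert-butyldimethylsilyl trifluoromethanesulfonate, CC(C)(C)[Si](C)(C)OS(=O)(=O)C(F)(F)F
Why: Soft enolisation (silyl triflate/tertiary amine) at the only enolisable position, the isopropyl methine, should give the cross-conjugated 2-silyloxydiene, for which no stereoisomers exist.

**Step 2**
Reactants: 3 prop-2-yn-1-ol
Product: 4 tert-butyl(diphenyl)(prop-2-yn-1-yloxy)silane
Conditions: TBDPSCl, imidazole, CH2Cl2, 0 → 20 °C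
Reagents that add atoms: tert-butyl(chloro)diphenylsilane, CC(C)(C)[Si](Cl)(c1ccccc1)c1ccccc1
Why: Imidazole-mediated silylation of a primary alcohol; the TBDPS group has no hydrogen in a 1,5-relationship to the later C8 vinyl radical and resists the acidic catalyst of step 5.

**Step 3**
Reactants: 4 tert-butyl(diphenyl)(prop-2-yn-1-yloxy)silane; 5 allyl bromide
Product: 6 {[(2Z)-2-bromohexa-2,5-dien-1-yl]oxy}(tert-butyl)diphenylsilane
Conditions: PdBr2(PhCN)2 (3 mol %), neat 5 (6 equiv), slow addition of 4, 0 → 20 °C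
Reagents that add atoms: none
Why: Palladium-catalysed bromoallylation of a terminal alkyne: cis-bromopalladation by PdBr2 puts bromine on the internal carbon, the alkenylpalladium inserts the alkene of allyl bromide and β-bromide elimination returns PdBr2, which should give the (Z)-1-bromo-1,4-diene (its geometry is lost later at the vinyl radical).

**Step 4**
Reactants: 6 {[(2Z)-2-bromohexa-2,5-dien-1-yl]oxy}(tert-butyl)diphenylsilane; 7 methacrolein
Product: 8 (2E,5Z)-6-bromo-7-{[tert-butyl(diphenyl)silyl]oxy}-2-methylhepta-2,5-dienal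
Conditions: second-generation Grubbs catalyst (5 mol %), 7 (5 equiv), 1,4-benzoquinone (10 mol %), CH2Cl2, 40 °C
Reagents that add atoms: none
Why: Olefin cross-metathesis of a monosubstituted alkene with methacrolein, which should be E-selective for steric reasons, while the trisubstituted bromoalkene does not engage the ruthenium carbene.

**Step 5**
Reactants: 8 (2E,5Z)-6-bromo-7-{[tert-butyl(diphenyl)silyl]oxy}-2-methylhepta-2,5-dienal; 2 tert-butyl(dimethyl)[(4-methylpenta-1,3-dien-3-yl)oxy]silane
Product: 9 (1R,6R)-6-[(2Z)-3-bromo-4-{[tert-butyl(diphenyl)silyl]oxy}but-2-en-1-yl]-4-{[tert-butyl(dimethyl)silyl]oxy}-1,5,5-trimethylcyclohex-3-ene-1-carbaldehyde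
Conditions: (S)-3,3-diphenyl-1-(2-methylphenyl)tetrahydro-1H,3H-pyrrolo[1,2-c][1,3,2]oxazaborole (20 mol %), Tf2NH (18 mol %), 2 (2 equiv), CH2Cl2, −78 → −40 °C; Et3N quench
Reagents that add atoms: none
Why: Proposed new method: the triflimide-protonated oxazaborolidine binds the formyl oxygen of 8 (formyl C–H···O contact, s-trans enal stacked over a phenyl group), and the silyl enol ether terminus C4 of 2 attacks the β-carbon C5 while C1 closes onto C10 in a strongly asynchronous [4+2] cycloaddition that leaves the C2=C3 silyl enol ether. The closest known reactions are the cationic oxazaborolidine-catalysed Diels–Alder additions of 2-silyloxybutadienes to (E)-2-methyl-2-alkenals and the AlBr3/AlMe3-catalysed cycloadditions of 4,4-disubstituted 2-silyloxydienes to 2-methyl enones, which build the same vicinal quaternary pattern; new is the pairing of the chiral cation with a diene that is fully substituted at its nucleophilic end. Ring A is closed by intermolecular [4π+2π] addition (if the second bond lags, by 6-endo-trig attack of the boron enolate carbon C10 on the silyloxyallyl cation terminus C1). C5 and C10 are set relative to each other by the E geometry of the enal (C9 and C6 become trans on ring A, the later trans ring fusion) and absolutely by the catalyst, whose (S) form should expose the C5 Si/C10 Re face; the diene termini carry no stereo-information, so endo/exo is irrelevant. The step needs para regiochemistry, secured by matched polarity (nucleophilic C4, electrophilic C5), and 1,4- over 1,2-addition, which the α-methyl group, the catalyst bound at the formyl group and the bulk of the tetrasubstituted enol ether carbon should favour.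

**Step 6**
Reactants: 10 (3R)-5-methoxy-3-methyl-5-oxopentanoic acid
Product: 11 methyl (3R)-5-hydroxy-3-methylpentanoate
Conditions: BH3·SMe2, THF, −10 → 20 °C; MeOH quench
Reagents that add atoms: none
Why: Chemoselective borane reduction of a carboxylic acid (via the acyloxyborane) beside a methyl ester; the stereocentre is not touched and the crude hydroxy ester is used before it can lactonise.

**Step 7**
Reactants: 11 methyl (3R)-5-hydroxy-3-methylpentanoate
Product: 12 methyl (3S)-5-iodo-3-methylpentanoate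
Conditions: I2, PPh3, imidazole, CH2Cl2, 0 °C
Reagents that add atoms: iodine, II
Why: Appel-type iodination of a primary alcohol by SN2 displacement of the alkoxyphosphonium ion; the descriptor changes to S only through the priority rules.

**Step 8**
Reactants: 12 methyl (3S)-5-iodo-3-methylpentanoate
Product: 13 [(3S)-5-methoxy-3-methyl-5-oxopentyl]triphenylphosphonium iodide
Conditions: PPh3, MeCN, 80 °C
Reagents that add atoms: triphenylphosphine, c1ccc(cc1)P(c1ccccc1)c1ccccc1
Why: SN2 quaternisation of triphenylphosphine by a primary iodide (phosphonium salt formation).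

**Step 9**
Reactants: 13 [(3S)-5-methoxy-3-methyl-5-oxopentyl]triphenylphosphonium iodide; 9 (1R,6R)-6-[(2Z)-3-bromo-4-{[tert-butyl(diphenyl)silyl]oxy}but-2-en-1-yl]-4-{[tert-butyl(dimethyl)silyl]oxy}-1,5,5-trimethylcyclohex-3-ene-1-carbaldehyde
Product: 15 methyl (3R,5Z)-6-[(1S,6S)-6-[(2Z)-3-bromo-4-{[tert-butyl(diphenyl)silyl]oxy}but-2-en-1-yl]-4-{[tert-butyl(dimethyl)silyl]oxy}-1,5,5-trimethylcyclohex-3-en-1-yl]-3-methylhex-5-enoate, via phosphorus ylide 14 (not isolated)
Conditions: NaN(SiMe3)2, THF, −78 °C; then 9, −78 → 20 °C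
Reagents that add atoms: none
Why: Wittig olefination with a non-stabilised ylide under salt-free conditions, which should give the Z alkene from the non-enolisable neopentyl aldehyde at low temperature before the ylide can attack its own ester; the alkene geometry is erased in step 10.

**Step 10**
Reactants: 15 methyl (3R,5Z)-6-[(1S,6S)-6-[(2Z)-3-bromo-4-{[tert-butyl(diphenyl)silyl]oxy}but-2-en-1-yl]-4-{[tert-butyl(dimethyl)silyl]oxy}-1,5,5-trimethylcyclohex-3-en-1-yl]-3-methylhex-5-enoate
Product: 16 methyl (3R)-5-[(1S,4aS,8aS)-6-{[tert-butyl(dimethyl)silyl]oxy}-2-({[tert-butyl(diphenyl)silyl]oxy}methyl)-5,5,8a-trimethyl-1,4,4a,5,8,8a-hexahydronaphthalen-1-yl]-3-methylpentanoate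
Conditions: Bu3SnH (1.3 equiv, syringe pump), AIBN (azobisisobutyronitrile, 0.2 equiv), benzene (0.01 M), 80 °C
Reagents that add atoms: none
Why: Tin hydride-mediated 6-exo-trig vinyl radical cyclisation: the rapidly inverting C8 radical attacks C9 through a half-chair transition state in which the alkene carbon C11 is pseudo-equatorial (cis to the angular methyl C20, its Z substituent pointing away from the forming ring), which should set C9 as required, and the C11 radical is then reduced by Bu3SnH.

**Step 11**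
Reactants: 16 methyl (3R)-5-[(1S,4aS,8aS)-6-{[tert-butyl(dimethyl)silyl]oxy}-2-({[tert-butyl(diphenyl)silyl]oxy}methyl)-5,5,8a-trimethyl-1,4,4a,5,8,8a-hexahydronaphthalen-1-yl]-3-methylpentanoate
Product: 17 methyl (3R)-5-[(1S,4aS,8aS)-2-(hydroxymethyl)-5,5,8a-trimethyl-6-oxo-1,4,4a,5,6,7,8,8a-octahydronaphthalen-1-yl]-3-methylpentanoate
Conditions: TBAF, AcOH, THF, 0 → 20 °C
Reagents that add atoms: none
Why: Fluoride-induced desilylation cleaves the TBDPS ether and the silyl enol ether, whose enolate is protonated by the acetic acid buffer to the C3 ketone; C5 and C10 are not epimerisable.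

**Step 12**
Reactants: 17 methyl (3R)-5-[(1S,4aS,8aS)-2-(hydroxymethyl)-5,5,8a-trimethyl-6-oxo-1,4,4a,5,6,7,8,8a-octahydronaphthalen-1-yl]-3-methylpentanoate
Product: 18 methyl (3R)-5-[(1S,4aS,6R,8aS)-6-hydroxy-2-(hydroxymethyl)-5,5,8a-trimethyl-1,4,4a,5,6,7,8,8a-octahydronaphthalen-1-yl]-3-methylpentanoate (CNP0313905.1)
Conditions: NaBH4, MeOH, 0 °C
Reagents that add atoms: none
Why: Borohydride reduction of a 4,4-dimethyl-3-ketone on a trans-decalin, where axial hydride delivery from the face opposite the angular methyl and the axial C4 methyl should give the equatorial (6R) alcohol while the methyl ester and the allylic alcohol stay untouched.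

**Compound list**
1 | 4-methylpent-1-en-3-one | C=CC(=O)C(C)C | starting material
2 | tert-butyl(dimethyl)[(4-methylpenta-1,3-dien-3-yl)oxy]silane | C=CC(O[Si](C)(C)C(C)(C)C)=C(C)C | intermediate
3 | prop-2-yn-1-ol | C#CCO | starting material
4 | tert-butyl(diphenyl)(prop-2-yn-1-yloxy)silane | C#CCO[Si](c1ccccc1)(c1ccccc1)C(C)(C)C | intermediate
5 | allyl bromide (3-bromoprop-1-ene) | C=CCBr | starting material
6 | {[(2Z)-2-bromohexa-2,5-dien-1-yl]oxy}(tert-butyl)diphenylsilane | C=CC/C=C(\Br)CO[Si](c1ccccc1)(c1ccccc1)C(C)(C)C | intermediate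
7 | methacrolein (2-methylprop-2-enal) | C=C(C)C=O | starting material
8 | (2E,5Z)-6-bromo-7-{[tert-butyl(diphenyl)silyl]oxy}-2-methylhepta-2,5-dienal | O=C/C(C)=C/C/C=C(\Br)CO[Si](c1ccccc1)(c1ccccc1)C(C)(C)C | intermediate
9 | (1R,6R)-6-[(2Z)-3-bromo-4-{[tert-butyl(diphenyl)silyl]oxy}but-2-en-1-yl]-4-{[tert-butyl(dimethyl)silyl]oxy}-1,5,5-trimethylcyclohex-3-ene-1-carbaldehyde | O=C[C@]1(C)CC=C(O[Si](C)(C)C(C)(C)C)C(C)(C)[C@H]1C/C=C(\Br)CO[Si](c1ccccc1)(c1ccccc1)C(C)(C)C | intermediate
10 | (3R)-5-methoxy-3-methyl-5-oxopentanoic acid ((R)-monomethyl 3-methylglutarate) | COC(=O)C[C@H](C)CC(=O)O | starting material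
11 | methyl (3R)-5-hydroxy-3-methylpentanoate | COC(=O)C[C@H](C)CCO | intermediate
12 | methyl (3S)-5-iodo-3-methylpentanoate | COC(=O)C[C@H](C)CCI | intermediate
13 | [(3S)-5-methoxy-3-methyl-5-oxopentyl]triphenylphosphonium iodide | COC(=O)C[C@H](C)CC[P+](c1ccccc1)(c1ccccc1)c1ccccc1.[I-] | intermediate
14 | methyl (3S)-3-methyl-5-(triphenyl-λ5-phosphanylidene)pentanoate (ylide, not isolated) | COC(=O)C[C@H](C)CC=P(c1ccccc1)(c1ccccc1)c1ccccc1 | intermediate
15 | methyl (3R,5Z)-6-[(1S,6S)-6-[(2Z)-3-bromo-4-{[tert-butyl(diphenyl)silyl]oxy}but-2-en-1-yl]-4-{[tert-butyl(dimethyl)silyl]oxy}-1,5,5-trimethylcyclohex-3-en-1-yl]-3-methylhex-5-enoate | COC(=O)C[C@H](C)C/C=C\[C@]1(C)CC=C(O[Si](C)(C)C(C)(C)C)C(C)(C)[C@H]1C/C=C(\Br)CO[Si](c1ccccc1)(c1ccccc1)C(C)(C)C | intermediate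
16 | methyl (3R)-5-[(1S,4aS,8aS)-6-{[tert-butyl(dimethyl)silyl]oxy}-2-({[tert-butyl(diphenyl)silyl]oxy}methyl)-5,5,8a-trimethyl-1,4,4a,5,8,8a-hexahydronaphthalen-1-yl]-3-methylpentanoate | COC(=O)C[C@H](C)CC[C@@H]1C(CO[Si](c3ccccc3)(c3ccccc3)C(C)(C)C)=CC[C@@H]2C(C)(C)C(O[Si](C)(C)C(C)(C)C)=CC[C@@]12C | intermediate
17 | methyl (3R)-5-[(1S,4aS,8aS)-2-(hydroxymethyl)-5,5,8a-trimethyl-6-oxo-1,4,4a,5,6,7,8,8a-octahydronaphthalen-1-yl]-3-methylpentanoate | COC(=O)C[C@H](C)CC[C@@H]1C(CO)=CC[C@@H]2C(C)(C)C(=O)CC[C@@]12C | intermediate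
18 | methyl (3R)-5-[(1S,4aS,6R,8aS)-6-hydroxy-2-(hydroxymethyl)-5,5,8a-trimethyl-1,4,4a,5,6,7,8,8a-octahydronaphthalen-1-yl]-3-methylpentanoate | COC(=O)C[C@H](C)CC[C@@H]1C(CO)=CC[C@@H]2C(C)(C)[C@H](O)CC[C@@]12C | target

**Step count**
Total step count: 12. Longest linear sequence: 8 steps (steps 2, 3, 4, 5, 9, 10, 11, 12).

**Steps most likely to fail**

Step 5. The silyl enol ether may add 1,2 to the catalyst-bound formyl group (Mukaiyama aldol) faster than it cyclises, the hindered diene may be protodesilylated before it reacts, or facial discrimination may erode with so crowded a diene. The fallback uses known chemistry, sets out from 6 and returns at 9. Cross-metathesis of 6 with (1R,2S,5R)-menthyl methacrylate (second-generation Grubbs catalyst, CH2Cl2, 40 °C) should give the menthyl (2E,5Z)-dienoate F1, whose ester carbonyl is not prone to 1,2-addition. The established AlBr3/AlMe3-catalysed cycloaddition of hindered 2-silyloxydienes with α-methyl-substituted dienophiles (2, toluene/CH2Cl2, 0 °C) should then give two diastereomeric adducts that are separated by chromatography, the wanted one being the menthyl (1R,6R)-cyclohexenecarboxylate F2. Reduction with DIBAL (CH2Cl2, −78 → 0 °C) should give the neopentyl alcohol F3, and oxidation with Dess–Martin periodinane gives 9. The absolute configuration then rests on separation of diastereomers, not on catalysis.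

Step 10. The vinyl radical may be reduced by the stannane, or may close in the 7-endo mode at C11, before it reaches the neopentylic carbon C9; facial selectivity at C9 may also be insufficient. The fallback sets out from 9 and returns at 17. Horner–Wadsworth–Emmons olefination of 9 with 2-(trimethylsilyl)ethyl (diethoxyphosphoryl)acetate (NaH, THF) should give the (E)-enoate F4, whose β-carbon C9 is a polarity-matched, regiochemically unambiguous radical acceptor. Bu3SnH/AIBN should then give the bicyclic 2-(trimethylsilyl)ethyl acetate F5. TBAF in THF removes all three silicon groups and should give the keto hydroxy acid F6. Mixed Kolbe electrolysis of F6 with an excess of 10 (MeOH, partial neutralisation with NaOMe, Pt electrodes, constant current) joins the C11 radical to the radical derived from 10 and should give 17 with C13 taken unchanged from 10.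

Step 4. Ruthenium hydride species may shift the skipped diene into conjugation, or turnover with the electron-poor, 1,1-disubstituted methacrolein may stall. The fallback sets out from 6 and returns at 8. Lemieux–Johnson cleavage of the monosubstituted alkene of 6 (OsO4 cat., NaIO4, 2,6-lutidine, dioxane/water) should give the β,γ-unsaturated (3Z)-bromo aldehyde F7. It is used at once in a Wittig reaction with the stabilised ylide Ph3P=C(CH3)CHO (toluene, 20–50 °C), which should give 8 with E geometry.

**Further compounds**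
F1 | step 5 | (1R,2S,5R)-5-methyl-2-(propan-2-yl)cyclohexyl (2E,5Z)-6-bromo-7-{[tert-butyl(diphenyl)silyl]oxy}-2-methylhepta-2,5-dienoate | C[C@@H]1CC[C@H]([C@@H](C1)OC(=O)/C(C)=C/C/C=C(\Br)CO[Si](c2ccccc2)(c2ccccc2)C(C)(C)C)C(C)C
F2 | step 5 | (1R,2S,5R)-5-methyl-2-(propan-2-yl)cyclohexyl (1R,6R)-6-[(2Z)-3-bromo-4-{[tert-butyl(diphenyl)silyl]oxy}but-2-en-1-yl]-4-{[tert-butyl(dimethyl)silyl]oxy}-1,5,5-trimethylcyclohex-3-ene-1-carboxylate | C[C@@H]1CC[C@H]([C@@H](C1)OC(=O)[C@]2(C)CC=C(O[Si](C)(C)C(C)(C)C)C(C)(C)[C@H]2C/C=C(\Br)CO[Si](c3ccccc3)(c3ccccc3)C(C)(C)C)C(C)C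
F3 | step 5 | [(1R,6S)-6-[(2Z)-3-bromo-4-{[tert-butyl(diphenyl)silyl]oxy}but-2-en-1-yl]-4-{[tert-butyl(dimethyl)silyl]oxy}-1,5,5-trimethylcyclohex-3-en-1-yl]methanol | OC[C@]1(C)CC=C(O[Si](C)(C)C(C)(C)C)C(C)(C)[C@H]1C/C=C(\Br)CO[Si](c1ccccc1)(c1ccccc1)C(C)(C)C
F4 | step 10 | 2-(trimethylsilyl)ethyl (2E)-3-[(1S,6S)-6-[(2Z)-3-bromo-4-{[tert-butyl(diphenyl)silyl]oxy}but-2-en-1-yl]-4-{[tert-butyl(dimethyl)silyl]oxy}-1,5,5-trimethylcyclohex-3-en-1-yl]prop-2-enoate | C[Si](C)(C)CCOC(=O)/C=C/[C@]1(C)CC=C(O[Si](C)(C)C(C)(C)C)C(C)(C)[C@H]1C/C=C(\Br)CO[Si](c1ccccc1)(c1ccccc1)C(C)(C)C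
F5 | step 10 | 2-(trimethylsilyl)ethyl [(1S,4aS,8aS)-6-{[tert-butyl(dimethyl)silyl]oxy}-2-({[tert-butyl(diphenyl)silyl]oxy}methyl)-5,5,8a-trimethyl-1,4,4a,5,8,8a-hexahydronaphthalen-1-yl]acetate | C[Si](C)(C)CCOC(=O)C[C@@H]1C(CO[Si](c3ccccc3)(c3ccccc3)C(C)(C)C)=CC[C@@H]2C(C)(C)C(O[Si](C)(C)C(C)(C)C)=CC[C@@]12C
F6 | step 10 | [(1S,4aS,8aS)-2-(hydroxymethyl)-5,5,8a-trimethyl-6-oxo-1,4,4a,5,6,7,8,8a-octahydronaphthalen-1-yl]acetic acid | OC(=O)C[C@@H]1C(CO)=CC[C@@H]2C(C)(C)C(=O)CC[C@@]12C
F7 | step 4 | (3Z)-4-bromo-5-{[tert-butyl(diphenyl)silyl]oxy}pent-3-enal | O=CC/C=C(\Br)CO[Si](c1ccccc1)(c1ccccc1)C(C)(C)C
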